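**Retrosynthetic overview**
1. Ring E (the oxepine) is closed last by cutting both O2'–C(=CMe2) and C3–CH2. This gives flavone 16 (free 2'-OH, C3–SnBu3) and propargylic carbonate 19, joined in one palladium-catalysed (5+2) annulation.
2. Enabling feature: the ether carbon of ring E lies between a ring CH2 (on C3 of ring C) and an exocyclic CMe2. This 2-oxyallyl triad maps onto a 1,1-dimethylpropargyl unit attacked by oxygen at its central carbon. O2' of ring B and C3 of ring C are 1,5-related through C2'–C1'–C2, so they bridge the central carbon and the CH2 terminus in a seven-membered ring.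
3. 16 comes from flavone 13 by C3 lithiation/stannylation and desilylation. Ring C of 13 comes from diketone 12, made from acetophenone 6 and aroyl chloride 10 (Baker–Venkataraman logic).
4. 6 comes from acetophenone 1: ring D by chromenylation with prenal, then the C-prenyl group by O-prenylation and para-Claisen–Cope rearrangement.
5. Order of ring formation: rings A and B are bought, then D (step 1), C (step 7), E (step 11).

Key step: step 11

Remark: the target has no stereocentre and no stereogenic double bond, so no descriptor is needed; catalyst-bound species of catalytic cycles are described in the Why lines and carry no number, every other non-isolated intermediate is numbered; compounds 1, 7 and 17 are taken as commercial.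

**Step 1**
Reactants: 1 1-(2,4-dihydroxy-6-methoxyphenyl)ethanone
Product: 3 1-(5-hydroxy-7-methoxy-2,2-dimethyl-2H-chromen-6-yl)ethanone, via oxatriene 2 (not isolated)
Conditions: 3-methylbut-2-enal (1.5 equiv), ethylenediammonium diacetate (10 mol %), xylene, 140 °C
Reagents that add atoms: 3-methylbut-2-enal, CC(C)=CC=O
Why: Amine-catalysed domino Knoevenagel-type condensation and 6π-oxa-electrocyclisation (chromenylation); the hydrogen-bonded 2-OH stays bound to the acetyl group, so the free 4-OH becomes the ring oxygen and the carbon between the two hydroxyls, the most nucleophilic one, takes the C3 unit.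

**Step 2**
Reactants: 3 1-(5-hydroxy-7-methoxy-2,2-dimethyl-2H-chromen-6-yl)ethanone
Product: 4 1-[7-methoxy-2,2-dimethyl-5-(3-methylbut-2-enyloxy)-2H-chromen-6-yl]ethanone
Conditions: 1-bromo-3-methylbut-2-ene (1.5 equiv), K2CO3 (2 equiv), DMF, 50 °C
Reagents that add atoms: 1-bromo-3-methylbut-2-ene (prenyl bromide), CC(C)=CCBr
Why: Williamson etherification of the chelated phenol; K2CO3 in DMF favours O- over C-alkylation and is too weak to enolise the ketone.

**Step 3**
Reactants: 4 1-[7-methoxy-2,2-dimethyl-5-(3-methylbut-2-enyloxy)-2H-chromen-6-yl]ethanone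
Product: 6 1-[5-hydroxy-7-methoxy-2,2-dimethyl-8-(3-methylbut-2-enyl)-2H-chromen-6-yl]ethanone, via ortho-dienone 5 (not isolated)
Conditions: N,N-diethylaniline, 200 °C, sealed tube, argon
Reagents that add atoms: none
Why: Para-Claisen–Cope rearrangement: both ortho positions of the aryl prenyl ether are substituted, so the [3,3] shift to the ortho-dienone is followed by a Cope [3,3] shift to the free para carbon and tautomerisation, and the two allylic inversions return a normal prenyl group.

**Step 4**
Reactants: 7 2-hydroxy-4,5-dimethoxybenzoic acid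
Product: 9 4,5-dimethoxy-2-(triisopropylsilyloxy)benzoic acid, via silyl ester 8 (not isolated)
Conditions: i-Pr3SiCl (2.3 equiv), imidazole (5 equiv), DMF, rt; then AcOH–THF–H2O, rt
Reagents that add atoms: chlorotriisopropylsilane, CC(C)[Si](Cl)(C(C)C)C(C)C
Why: Silylation of phenol and acid followed by selective solvolysis of the far more labile silyl ester, which leaves the hindered aryl silyl ether in place.

**Step 5**
Reactants: 9 4,5-dimethoxy-2-(triisopropylsilyloxy)benzoic acid
Product: 10 4,5-dimethoxy-2-(triisopropylsilyloxy)benzoyl chloride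
Conditions: (COCl)2 (1.3 equiv), DMF (cat.), CH2Cl2, 0 °C to rt; volatiles removed, used crude
Reagents that add atoms: oxalyl chloride, ClC(=O)C(Cl)=O
Why: Acid chloride formation through the Vilsmeier-type chloroiminium ion, under conditions that the aryl triisopropylsilyl ether tolerates.

**Step 6**
Reactants: 6 1-[5-hydroxy-7-methoxy-2,2-dimethyl-8-(3-methylbut-2-enyl)-2H-chromen-6-yl]ethanone; 10 4,5-dimethoxy-2-(triisopropylsilyloxy)benzoyl chloride
Product: 12 1-[4,5-dimethoxy-2-(triisopropylsilyloxy)phenyl]-3-[5-hydroxy-7-methoxy-2,2-dimethyl-8-(3-methylbut-2-enyl)-2H-chromen-6-yl]propane-1,3-dione, via dilithium dianion 11 (not isolated)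
Conditions: LiN(SiMe3)2 (3.2 equiv), THF, −78 to −10 °C; then 10 (1.1 equiv), −78 °C to rt; AcOH quench
Reagents that add atoms: none
Why: One-pot variant of the Baker–Venkataraman synthesis: the dilithium enolate–phenolate is acylated at carbon (or at oxygen and then rearranged by the excess base) to the 1,3-diketone, whose deprotonation by the third equivalent of base prevents over-acylation.

**Step 7**
Reactants: 12 the 1,3-diketone of step 6
Product: 13 2-[4,5-dimethoxy-2-(triisopropylsilyloxy)phenyl]-5-methoxy-8,8-dimethyl-6-(3-methylbut-2-enyl)-4H,8H-pyrano[2,3-h]chromen-4-one (flavone numbering: 5-OMe, 6-prenyl, 7,8-fused 2,2-dimethylpyran, 2'-OSi(i-Pr)3, 4',5'-OMe, 3-H)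
Conditions: TsOH·H2O (10 mol %), toluene, 60 °C
Reagents that add atoms: none
Why: Acid-catalysed cyclodehydration of the o-hydroxyaryl 1,3-diketone to the 4H-chromen-4-one; only the ring A phenol is free, so the silyl ether on ring B excludes the isomeric closure.

**Step 8**
Reactants: 13 the 3-H flavone silyl ether of step 7
Product: 15 2-[4,5-dimethoxy-2-(triisopropylsilyloxy)phenyl]-5-methoxy-8,8-dimethyl-6-(3-methylbut-2-enyl)-3-(tributylstannyl)-4H,8H-pyrano[2,3-h]chromen-4-one, via 3-lithioflavone 14 (not isolated)
Conditions: LiN(i-Pr)2 (1.3 equiv), THF, −78 °C, 30 min; then Bu3SnCl (1.5 equiv), −78 to 0 °C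
Reagents that add atoms: tributyltin chloride, CCCC[Sn](Cl)(CCCC)CCCC
Why: Carbonyl-directed C3 lithiation of a flavone with a lithium amide and trapping of the alkenyllithium with the tin chloride, a known way to 3-substituted flavones that needs no electrophilic halogen and so spares the prenyl and chromene double bonds.

**Step 9**
Reactants: 15 the 3-stannyl flavone silyl ether of step 8
Product: 16 2-(2-hydroxy-4,5-dimethoxyphenyl)-5-methoxy-8,8-dimethyl-6-(3-methylbut-2-enyl)-3-(tributylstannyl)-4H,8H-pyrano[2,3-h]chromen-4-one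
Conditions: Bu4NF (1.2 equiv), AcOH (1.2 equiv), THF, 0 °C
Reagents that add atoms: none
Why: Fluoride-mediated cleavage of the aryl silyl ether, buffered with AcOH so that the alkenylstannane and the chromone are not exposed to free phenoxide or fluoride.

**Step 10**
Reactants: 17 2-methylbut-3-yn-2-ol
Product: 19 methyl 2-methylbut-3-yn-2-yl carbonate, via lithium alkoxide 18 (not isolated)
Conditions: n-BuLi (1.05 equiv), THF, −78 °C; then ClCO2Me (1.1 equiv), −78 °C to rt
Reagents that add atoms: methyl chloroformate, COC(Cl)=O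
Why: O-Acylation of the lithium alkoxide of a tertiary propargylic alcohol with a chloroformate.

**Step 11**
Reactants: 16 the 2'-hydroxy-3-(tributylstannyl)flavone of step 9; 19 methyl 2-methylbut-3-yn-2-yl carbonate
Product: 20 target CNP0192589.0 (the flavone of 16 in which O2' and C3 are bridged by C(=CMe2)–CH2, O2' on the alkylidene carbon and CH2 on C3)
Conditions: 19 (1.5 equiv), Pd2(dba)3·CHCl3 (5 mol %), DPEphos (12 mol %), THF (0.01 M), 65 °C, argon; chromatography on Et3N-washed silica
Reagents that add atoms: none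
Why: Proposed new method: a palladium-catalysed domino (5+2) annulation in which zerovalent palladium ionises carbonate 19 to a cationic η3-propargyl/allenyl complex, the ring B phenoxide of 16 adds to its central carbon and protonation of the resulting palladacyclobutene gives a 2-aryloxy-π-allyl complex of divalent palladium, which is closed onto C3 by intramolecular tin-to-palladium transmetalation and allyl–alkenyl reductive elimination; the closest known reaction types are the palladium-catalysed reaction of propargylic carbonates with phenols and other bis-nucleophiles (central-carbon attack, then allylic substitution) and the Stille coupling of allylic carbonates with alkenylstannanes, and their merger in one catalytic cycle is the new element. The oxepine is closed by C3–CH2 bond formation from an eight-membered palladacycle after its O–C bond has been made intermolecularly, and no stereocentre arises because the new alkene carries two identical methyl groups. Phenoxide addition must precede tin–palladium exchange (otherwise a 3-allenylflavone results), which the chelating bisphosphine secures by keeping the propargyl complex cationic and coordinatively saturated while the liberated methoxide generates the phenoxide at once. C–C bond formation must occur at the CH2 and not at the CMe2 terminus, which sterics secure since both termini would give a seven-membered ring. Ring closure must beat intermolecular O-allylation, which high dilution and the reversibility of aryl allyl ether formation under zerovalent palladium secure. Loss of CO2 and formation of the Sn–O bond of Bu3SnOMe drive the sequence.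

**Compound list**
1 | 1-(2,4-dihydroxy-6-methoxyphenyl)ethanone | CC(=O)c1c(O)cc(O)cc1OC | starting material
2 | 4-acetyl-3-hydroxy-5-methoxy-2-(3-methylbut-2-enylidene)cyclohexa-3,5-dien-1-one (oxatriene) | CC(=O)C1=C(O)C(=CC=C(C)C)C(=O)C=C1OC | intermediate
3 | 1-(5-hydroxy-7-methoxy-2,2-dimethyl-2H-chromen-6-yl)ethanone | CC(=O)c1c(O)c2C=CC(C)(C)Oc2cc1OC | intermediate
4 | 1-[7-methoxy-2,2-dimethyl-5-(3-methylbut-2-enyloxy)-2H-chromen-6-yl]ethanone | CC(=O)c1c(OCC=C(C)C)c2C=CC(C)(C)Oc2cc1OC | intermediate
5 | 6-acetyl-7-methoxy-2,2-dimethyl-6-(2-methylbut-3-en-2-yl)-2H-chromen-5(6H)-one (ortho-dienone) | CC(=O)C1(C(C)(C)C=C)C(=O)C2=C(OC(C)(C)C=C2)C=C1OC | intermediate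
6 | 1-[5-hydroxy-7-methoxy-2,2-dimethyl-8-(3-methylbut-2-enyl)-2H-chromen-6-yl]ethanone | CC(=O)c1c(O)c2C=CC(C)(C)Oc2c(CC=C(C)C)c1OC | intermediate
7 | 2-hydroxy-4,5-dimethoxybenzoic acid | COc1cc(O)c(cc1OC)C(O)=O | starting material
8 | triisopropylsilyl 4,5-dimethoxy-2-(triisopropylsilyloxy)benzoate | COc1cc(O[Si](C(C)C)(C(C)C)C(C)C)c(cc1OC)C(=O)O[Si](C(C)C)(C(C)C)C(C)C | intermediate
9 | 4,5-dimethoxy-2-(triisopropylsilyloxy)benzoic acid | COc1cc(O[Si](C(C)C)(C(C)C)C(C)C)c(cc1OC)C(O)=O | intermediate
10 | 4,5-dimethoxy-2-(triisopropylsilyloxy)benzoyl chloride | COc1cc(O[Si](C(C)C)(C(C)C)C(C)C)c(cc1OC)C(Cl)=O | intermediate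
11 | dilithium enolate–phenolate of 6 | [Li+].[Li+].C=C([O-])c1c([O-])c2C=CC(C)(C)Oc2c(CC=C(C)C)c1OC | intermediate
12 | 1-[4,5-dimethoxy-2-(triisopropylsilyloxy)phenyl]-3-[5-hydroxy-7-methoxy-2,2-dimethyl-8-(3-methylbut-2-enyl)-2H-chromen-6-yl]propane-1,3-dione | COc1cc(O[Si](C(C)C)(C(C)C)C(C)C)c(cc1OC)C(=O)CC(=O)c1c(O)c2C=CC(C)(C)Oc2c(CC=C(C)C)c1OC | intermediate
13 | 2-[4,5-dimethoxy-2-(triisopropylsilyloxy)phenyl]-5-methoxy-8,8-dimethyl-6-(3-methylbut-2-enyl)-4H,8H-pyrano[2,3-h]chromen-4-one | COc1cc(O[Si](C(C)C)(C(C)C)C(C)C)c(cc1OC)-c1oc2c3c(c(CC=C(C)C)c(OC)c2c(=O)c1)OC(C)(C)C=C3 | intermediate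
14 | 3-lithio derivative of 13 | COc1cc(O[Si](C(C)C)(C(C)C)C(C)C)c(cc1OC)-c1oc2c3c(c(CC=C(C)C)c(OC)c2c(=O)c1[Li])OC(C)(C)C=C3 | intermediate
15 | 3-(tributylstannyl) derivative of 13 | COc1cc(O[Si](C(C)C)(C(C)C)C(C)C)c(cc1OC)-c1oc2c3c(c(CC=C(C)C)c(OC)c2c(=O)c1[Sn](CCCC)(CCCC)CCCC)OC(C)(C)C=C3 | intermediate
16 | 2-(2-hydroxy-4,5-dimethoxyphenyl)-5-methoxy-8,8-dimethyl-6-(3-methylbut-2-enyl)-3-(tributylstannyl)-4H,8H-pyrano[2,3-h]chromen-4-one | COc1cc(O)c(cc1OC)-c1oc2c3c(c(CC=C(C)C)c(OC)c2c(=O)c1[Sn](CCCC)(CCCC)CCCC)OC(C)(C)C=C3 | intermediate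
17 | 2-methylbut-3-yn-2-ol | CC(C)(O)C#C | starting material
18 | lithium 2-methylbut-3-yn-2-olate | [Li+].[O-]C(C)(C)C#C | intermediate
19 | methyl 2-methylbut-3-yn-2-yl carbonate | COC(=O)OC(C)(C)C#C | intermediate
20 | CNP0192589.0 (oxepine-bridged 5,4',5'-trimethoxy-6-prenyl-7,8-(2,2-dimethylpyrano)flavone) | COc1cc2c(cc1OC)-c1oc3c4c(c(CC=C(C)C)c(OC)c3c(=O)c1CC(=C(C)C)O2)OC(C)(C)C=C4 | target

**Totals and risks**
Total step count: 11. Longest linear sequence: 8 steps (steps 1, 2, 3, 6, 7, 8, 9, 11).

Steps most likely to fail: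

Step 11. The risks are tin-to-palladium exchange before phenoxide addition (coupling to an allene), β-hydride loss from the π-allyl intermediate to a 2-aryloxydiene, and intermolecular O-allylation that outruns ring closure. Fallback: the two ring bonds are made one after the other by known chemistry. Setting out from 16, a Stille allylation (Pd2(dba)3·CHCl3, AsPh3, THF, 50 °C) with 1,2-dibromo-3-methylbut-2-ene F1 should give 3-(2-bromo-3-methylbut-2-enyl)-2-(2-hydroxy-4,5-dimethoxyphenyl)-5-methoxy-8,8-dimethyl-6-(3-methylbut-2-enyl)-4H,8H-pyrano[2,3-h]chromen-4-one F2. F1 would be made from commercial 3-methylbuta-1,2-diene and Br2 in CH2Cl2 at −78 °C; its tertiary allylic isomer converges on the same allylpalladium species. A copper-catalysed intramolecular Ullmann-type O-vinylation of the phenol with the vinyl bromide (CuI, N,N-dimethylglycine, Cs2CO3, dioxane, 90 °C) would then close the oxepine and return to the route at 20.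

Step 8. The risks are competing deprotonation at the benzylic–allylic CH2 of the prenyl group, oxygen-to-carbon silyl migration in the lithio species, and incomplete metalation at the hindered C3. Fallback: the C3 handle is placed before ring C is closed. Setting out from 12, bromination at the central diketone carbon (NBS, CH2Cl2, −20 °C) should give 2-bromo-1-[4,5-dimethoxy-2-(triisopropylsilyloxy)phenyl]-3-[5-hydroxy-7-methoxy-2,2-dimethyl-8-(3-methylbut-2-enyl)-2H-chromen-6-yl]propane-1,3-dione F3. Cyclodehydration as in step 7 should give the 3-bromo analogue of 13 F4. Palladium-catalysed stannylation (Bu3SnSnBu3, Pd(PPh3)4, toluene, 100 °C) returns to the route at 15.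

Step 3. The risks are thermal loss of the prenyl ether as isoprene instead of rearrangement, side reactions of the acetyl-bearing ortho-dienone, and decomposition of the chromene at 200 °C. Fallback: the sigmatropic route is replaced by cross-coupling. Setting out from 3, iodination of the only free, triply oxygen-activated ring position (NIS, MeCN, 0 °C) should give 1-(5-hydroxy-8-iodo-7-methoxy-2,2-dimethyl-2H-chromen-6-yl)ethanone F5. A Suzuki–Miyaura coupling with 3-methylbut-2-enylboronic acid pinacol ester under ligand control for the linear product (Pd(OAc)2, bulky dialkylbiarylphosphine, K3PO4, THF–H2O, 40 °C) returns to the route at 6.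

**Further compounds**
F1 | step 11 | 1,2-dibromo-3-methylbut-2-ene | CC(C)=C(Br)CBr
F2 | step 11 | 3-(2-bromo-3-methylbut-2-enyl)-2-(2-hydroxy-4,5-dimethoxyphenyl)-5-methoxy-8,8-dimethyl-6-(3-methylbut-2-enyl)-4H,8H-pyrano[2,3-h]chromen-4-one | COc1cc(O)c(cc1OC)-c1oc2c3c(c(CC=C(C)C)c(OC)c2c(=O)c1CC(Br)=C(C)C)OC(C)(C)C=C3
F3 | step 8 | 2-bromo-1-[4,5-dimethoxy-2-(triisopropylsilyloxy)phenyl]-3-[5-hydroxy-7-methoxy-2,2-dimethyl-8-(3-methylbut-2-enyl)-2H-chromen-6-yl]propane-1,3-dione | COc1cc(O[Si](C(C)C)(C(C)C)C(C)C)c(cc1OC)C(=O)C(Br)C(=O)c1c(O)c2C=CC(C)(C)Oc2c(CC=C(C)C)c1OC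
F4 | step 8 | 3-bromo-2-[4,5-dimethoxy-2-(triisopropylsilyloxy)phenyl]-5-methoxy-8,8-dimethyl-6-(3-methylbut-2-enyl)-4H,8H-pyrano[2,3-h]chromen-4-one | COc1cc(O[Si](C(C)C)(C(C)C)C(C)C)c(cc1OC)-c1oc2c3c(c(CC=C(C)C)c(OC)c2c(=O)c1Br)OC(C)(C)C=C3
F5 | step 3 | 1-(5-hydroxy-8-iodo-7-methoxy-2,2-dimethyl-2H-chromen-6-yl)ethanone | CC(=O)c1c(O)c2C=CC(C)(C)Oc2c(I)c1OC
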